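(All runs are calculated for substances that don't exist; scatter was added.)

**Elm's tie.** In the elm run J stays small beside E. I call the J tie the fraction of the charge in J over the fraction in E, summing the readings at 0.417 min and 0.833 min to soften the scatter of 2 percentage points: 0.242, a rough reading. If J is a quasi-steady-state intermediate, its making and loss keep pace as E falls, so time drops out, and the tie is E's rate constant over the excess of J's rate constant above E's.

| setting | elm | larch | flask |
|---|---|---|---|
| E | 0.30 M | 0.30 M | 0.30 M |
| Q | 0.60 M (fed, over 12 s) | 0.60 M (fed, over 12 s) | 0.600 M (fed, over 12 s) |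
| G | 0.42 M | 0.66 M | 0.300 M |
| remark | run made earlier; the fed solution adds 0.25 times the starting volume | run made earlier; the fed solution adds 0.25 times the starting volume | the fed solution adds 0.25 times the starting volume |
| time |  |  | 4.0 min |

| run | time / min | E / % | J / % |
|---|---|---|---|
| elm | 0.417 | 26 | 4 |
| elm | 0.833 | 7 | 4 |
| elm | 2.00 | 1 | 0 |
| elm | 5.00 | 0 | 0 |
| larch | 1.33 | 2 | 1 |
| larch | 2.50 | 0 | 0 |
| larch | 4.00 | 2 | 2 |
| larch | 5.00 | 3 | 0 |

(scatter of a reading: 2 percentage points)

- E at 4.0 min, in percent of the E charged
- J at 4.0 min, in percent of the E charged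
- L at 4.0 min, in percent of the E charged
- Z at 4.0 min, in percent of the E charged

**The ladder.** Elm's E readings give E a half-life of 0.220 min, and the tie turns that into 2.57 s for J, also a reading. On the fastest rung stands J, whose half-life is shorter than the feed of 12 s, so J should ride on E throughout. Next come the feed and E's half-life, about equal, so E reacts while Q still enters. Highest stands 4.0 min, far longer than E's half-life, so in the flask I expect little E and J at the tie times E. The flask has G at 1.00 per E against elm's 1.40, so the tie crosses over roughly. Neither run shows L or Z.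

**The forecast.** It gives E 3%, J 1%, L 94% and Z 2%, holding that “G therefore looks like a promoter or catalyst”.

**The result.** The flask gives E 0.0188%, J 0.00560%, L 3.82% and Z 18.3%, while X holds 75.1%; it parts from the forecast at L and at Z, with L lower than forecast and Z higher than forecast.

    J + G → X (k = 1.50 L mol⁻¹ s⁻¹)
    Q + J → L (k = 0.260 L mol⁻¹ s⁻¹)
    L ⇌ D (K = 0.660, k = 0.0420 s⁻¹)
    Q + L → Z (k = 0.0650 L mol⁻¹ s⁻¹)
    E + Q → J (k = 0.210 L mol⁻¹ s⁻¹)

**At rest?** The flask's tie is 0.324 at 2.00 min and 0.298 at 4.00 min, so J still rides on E, which stands at 0.0188%. The neighbour with 1.2 M of E shows a tie of 0.223, with E at 56.4% beside Q at 0% of its own charge. The flask has not come to rest: at 40.0 min, X stays at 75.1%, L falls from 3.82% to 0%, D falls from 2.74% to 0%, and Z rises from 18.3% to 24.9%.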